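## Retrosynthetic overview
1. The target comes from one global deprotection. The upper chroman ring is closed last: a tethered resorcinol ether attacks a C4 benzylic cation (C4–C4a Friedel–Crafts), which gives the 3,4-trans relationship.
2. The C4–central-ring bond comes from the aryllithium of the finished lower (3R)-isoflavan (Br/Li exchange fixes the position ipso) and an α-aryl aldehyde masked as a 2-hydroxydihydrobenzofuran.
3. The key bond is C3–C1' of the upper unit. It joins the enamine of a 3-aryloxypropanal to 2-methoxy-1,4-benzoquinone, which acts as the polarity-reversed (electrophilic) form of the electron-rich ring B. Two natural donor carbons are joined, and the amine catalyst sets C3 as R.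
4. The lower unit comes from 7-benzyloxychroman-4-one and an aryl bromide by Pd α-arylation, site-selective bromination, transfer hydrogenation with dynamic kinetic resolution (sets 3R) and ionic deoxygenation. Ring order: lower chroman (bought), then a temporary dihydrobenzofuran lactol, then the upper chroman.

Labels and assumption: the upper unit is the 3,4-diarylchroman (C2, C3, C4, ring A, ring B = 2-hydroxy-4,5-dimethoxyphenyl), the central ring is the aryl group on C4, and the lower unit is the 3-arylchroman; lactols 7 and 8 are used as anomer mixtures and diol 19 as a C4 epimer mixture, because that carbon is planarised in step 10.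

## Route

**Step 1**
Reactants: 1 3-(benzyloxy)phenol; 2 2-(2-bromoethyl)-1,3-dioxolane
Product: 3 2-{2-[3-(benzyloxy)phenoxy]ethyl}-1,3-dioxolane
Conditions: K2CO3, DMF, 70 °C
Reagents that add atoms: none
Why: Williamson ether synthesis (SN2 of the phenoxide on a primary bromide), with the aldehyde kept as a base-stable dioxolane so that β-elimination of the new aryl ether cannot start.

**Step 2**
Reactants: 3 2-{2-[3-(benzyloxy)phenoxy]ethyl}-1,3-dioxolane
Product: 4 3-[3-(benzyloxy)phenoxy]propanal
Conditions: 2 M HCl, THF, rt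
Reagents that add atoms: water, O
Why: Acid-catalysed acetal hydrolysis, chosen because the β-aryloxy aldehyde tolerates dilute acid but not base, and no stereocentre is involved.

**Step 3 (key step)**
Reactants: 4 3-[3-(benzyloxy)phenoxy]propanal; 5 2-methoxy-1,4-benzoquinone
Product: 7 (3R)-3-{[3-(benzyloxy)phenoxy]methyl}-6-methoxy-2,3-dihydro-1-benzofuran-2,5-diol, via open-chain hydroquinone aldehyde 6 (not isolated)
Conditions: (R)-2-{bis[3,5-bis(trifluoromethyl)phenyl](trimethylsilyloxy)methyl}pyrrolidine (20 mol %), EtOH/H2O, 0 °C, 4 in slight excess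
Reagents that add atoms: none
Why: Enamine-catalysed asymmetric α-arylation of an aldehyde with a quinone (conjugate addition, then tautomerisation), in which the quinone is an aryl-cation equivalent for ring B, its C5 (β to the more electrophilic C1 carbonyl, the C4 carbonyl being a deactivated vinylogous ester) accepts the normally nucleophilic aldehyde α-carbon, the bulky side arm of the (R)-catalyst shields one enamine face so that C3 is set as R, and closure of 6 to lactol 7 protects the α-aryl aldehyde from racemisation.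

**Step 4**
Reactants: 7 (3R)-3-{[3-(benzyloxy)phenoxy]methyl}-6-methoxy-2,3-dihydro-1-benzofuran-2,5-diol
Product: 8 (3R)-3-{[3-(benzyloxy)phenoxy]methyl}-5,6-dimethoxy-2,3-dihydro-1-benzofuran-2-ol
Conditions: Me3SiCHN2, iPr2NEt (cat.), MeCN/MeOH 9:1, rt
Reagents that add atoms: trimethylsilyldiazomethane, C[Si](C)(C)C=[N+]=[N-]
Why: Diazoalkane O-methylation of a phenol, in which only the phenolic OH is acidic enough to protonate the diazo carbon, so the lactol OH stays free, the medium stays nearly neutral and C3 is not epimerised.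

**Step 5**
Reactants: 9 3-bromo-5-methoxyphenol
Product: 10 (3-bromo-5-methoxyphenoxy)triisopropylsilane
Conditions: iPr3SiCl, imidazole, DMF, rt
Reagents that add atoms: chlorotriisopropylsilane, CC(C)[Si](Cl)(C(C)C)C(C)C
Why: Imidazole-promoted silylation of a phenol, the bulky silyl group being needed in step 8 to shield both ring positions next to it.

**Step 6**
Reactants: 11 7-hydroxychroman-4-one
Product: 12 7-(benzyloxy)chroman-4-one
Conditions: BnBr, K2CO3, acetone, reflux
Reagents that add atoms: benzyl bromide, BrCc1ccccc1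
Why: Williamson ether synthesis on the acidic phenol para to the ketone.

**Step 7**
Reactants: 10 (3-bromo-5-methoxyphenoxy)triisopropylsilane; 12 7-(benzyloxy)chroman-4-one
Product: 13 rac-7-(benzyloxy)-3-[3-methoxy-5-(triisopropylsilyloxy)phenyl]chroman-4-one
Conditions: Pd(OAc)2 (3 mol %), XPhos (6 mol %), K3PO4, toluene, 90 °C
Reagents that add atoms: none
Why: Palladium-catalysed ketone α-arylation of the Buchwald–Hartwig type (oxidative addition, enolate binding, reductive elimination) with a mild phosphate base that spares the aryl silyl ether, the new C3 centre being formed racemic and staying labile, which step 9 exploits.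

**Step 8**
Reactants: 13 rac-7-(benzyloxy)-3-[3-methoxy-5-(triisopropylsilyloxy)phenyl]chroman-4-one
Product: 14 rac-7-(benzyloxy)-3-[2-bromo-3-methoxy-5-(triisopropylsilyloxy)phenyl]chroman-4-one
Conditions: NBS (1 equiv), MeCN, −20 to 0 °C, dark
Reagents that add atoms: N-bromosuccinimide, O=C1CCC(=O)N1Br
Why: Electrophilic aromatic bromination in which ring A is deactivated by its acyl group and the two positions flanking the triisopropylsilyloxy group are sterically closed, so bromine enters the remaining activated carbon, ortho to OMe and para to the silyloxy group.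

**Step 9**
Reactants: 14 rac-7-(benzyloxy)-3-[2-bromo-3-methoxy-5-(triisopropylsilyloxy)phenyl]chroman-4-one
Product: 16 (3R)-7-(benzyloxy)-3-[2-bromo-3-methoxy-5-(triisopropylsilyloxy)phenyl]chroman, via cis-isoflavan-4-ol 15 (not isolated)
Conditions: RuCl[(R,R)-TsDPEN](p-cymene) (2 mol %), HCO2H/Et3N 5:2, EtOAc, 40 °C; then CH2Cl2, Et3SiH, CF3CO2H, −20 °C
Reagents that add atoms: none
Why: Noyori-type asymmetric transfer hydrogenation under dynamic kinetic resolution (Et3N racemises C3 through the enol while the (R,R)-catalyst reduces only the 3R ketone to the cis-(3R,4R)-alcohol 15), followed by ionic hydrogenation in which the 7-alkoxy-stabilised C4 cation takes hydride from Et3SiH faster than it loses the C3 proton, so the 3R centre survives.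

**Step 10**
Reactants: 16 (3R)-7-(benzyloxy)-3-[2-bromo-3-methoxy-5-(triisopropylsilyloxy)phenyl]chroman; 8 (3R)-3-{[3-(benzyloxy)phenoxy]methyl}-5,6-dimethoxy-2,3-dihydro-1-benzofuran-2-ol
Product: 21 (3R,4S)-7-(benzyloxy)-4-{2-[(3R)-7-(benzyloxy)chroman-3-yl]-6-methoxy-4-(triisopropylsilyloxy)phenyl}-3-(2-hydroxy-4,5-dimethoxyphenyl)chroman, via aryllithium 17 (not isolated), via lithium phenoxide aldehyde 18 (not isolated), via benzylic diol 19 (not isolated), via trans-dihydrobenzofuran 20 (not isolated)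
Conditions: 16, n-BuLi, THF, −78 °C; 8, n-BuLi (1 equiv), THF, −78 °C; combine, −78 to −30 °C; then CF3CO2H, CH2Cl2, −30 to 0 °C
Reagents that add atoms: none
Why: Bromine–lithium exchange fixes the nucleophilic carbon ipso, 1,2-addition of 17 to the unmasked aldehyde 18 makes the C4–aryl bond, and acid then ionises the dialkoxybenzylic alcohol 19 to a cation that is trapped reversibly by the phenol (20) and finally irreversibly by the tethered resorcinol ether para to its benzyloxy group (intramolecular Friedel–Crafts alkylation through a chair-like transition state with both aryl groups equatorial), which sets C4 as S, trans to the untouched 3R centre.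

**Step 11**
Reactants: 21 (3R,4S)-7-(benzyloxy)-4-{2-[(3R)-7-(benzyloxy)chroman-3-yl]-6-methoxy-4-(triisopropylsilyloxy)phenyl}-3-(2-hydroxy-4,5-dimethoxyphenyl)chroman
Product: 22 (3R,4S)-3-(2-hydroxy-4,5-dimethoxyphenyl)-4-{4-hydroxy-2-[(3R)-7-hydroxychroman-3-yl]-6-methoxyphenyl}chroman-7-ol (CNP0266829.1)
Conditions: H2 (1 atm), 10% Pd/C, KHF2, MeOH/EtOAc, rt
Reagents that add atoms: none
Why: Catalytic hydrogenolysis of the two benzyl ethers and fluoride cleavage of the phenolic silyl ether run side by side in one flask because neither reagent disturbs the other, and no stereocentre carries a hydrogenolysable C–O bond.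

## Compound list
1 | 3-(benzyloxy)phenol | Oc1cccc(OCc2ccccc2)c1 | starting material
2 | 2-(2-bromoethyl)-1,3-dioxolane | BrCCC1OCCO1 | starting material
3 | 2-{2-[3-(benzyloxy)phenoxy]ethyl}-1,3-dioxolane | C1COC(CCOc2cccc(OCc3ccccc3)c2)O1 | intermediate
4 | 3-[3-(benzyloxy)phenoxy]propanal | O=CCCOc1cccc(OCc2ccccc2)c1 | intermediate
5 | 2-methoxy-1,4-benzoquinone | COC1=CC(=O)C=CC1=O | starting material
6 | (2R)-3-[3-(benzyloxy)phenoxy]-2-(2,5-dihydroxy-4-methoxyphenyl)propanal | O=C[C@@H](COc1cccc(OCc2ccccc2)c1)c1cc(O)c(OC)cc1O | intermediate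
7 | (3R)-3-{[3-(benzyloxy)phenoxy]methyl}-6-methoxy-2,3-dihydro-1-benzofuran-2,5-diol (anomers at C2) | OC1Oc2cc(OC)c(O)cc2[C@@H]1COc1cccc(OCc2ccccc2)c1 | intermediate
8 | (3R)-3-{[3-(benzyloxy)phenoxy]methyl}-5,6-dimethoxy-2,3-dihydro-1-benzofuran-2-ol (anomers at C2) | OC1Oc2cc(OC)c(OC)cc2[C@@H]1COc1cccc(OCc2ccccc2)c1 | intermediate
9 | 3-bromo-5-methoxyphenol | COc1cc(O)cc(Br)c1 | starting material
10 | (3-bromo-5-methoxyphenoxy)triisopropylsilane | COc1cc(Br)cc(O[Si](C(C)C)(C(C)C)C(C)C)c1 | intermediate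
11 | 7-hydroxychroman-4-one | O=C1CCOc2cc(O)ccc12 | starting material
12 | 7-(benzyloxy)chroman-4-one | O=C1CCOc2cc(OCc3ccccc3)ccc12 | intermediate
13 | rac-7-(benzyloxy)-3-[3-methoxy-5-(triisopropylsilyloxy)phenyl]chroman-4-one | O=C1C(COc2cc(OCc3ccccc3)ccc12)c1cc(OC)cc(O[Si](C(C)C)(C(C)C)C(C)C)c1 | intermediate
14 | rac-7-(benzyloxy)-3-[2-bromo-3-methoxy-5-(triisopropylsilyloxy)phenyl]chroman-4-one | O=C1C(COc2cc(OCc3ccccc3)ccc12)c1cc(O[Si](C(C)C)(C(C)C)C(C)C)cc(OC)c1Br | intermediate
15 | (3R,4R)-cis-7-(benzyloxy)-3-[2-bromo-3-methoxy-5-(triisopropylsilyloxy)phenyl]chroman-4-ol | COc1cc(O[Si](C(C)C)(C(C)C)C(C)C)cc([C@@H]2COc3cc(OCc4ccccc4)ccc3[C@@H]2O)c1Br | intermediate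
16 | (3R)-7-(benzyloxy)-3-[2-bromo-3-methoxy-5-(triisopropylsilyloxy)phenyl]chroman | COc1cc(O[Si](C(C)C)(C(C)C)C(C)C)cc([C@@H]2COc3cc(OCc4ccccc4)ccc3C2)c1Br | intermediate
17 | {2-[(3R)-7-(benzyloxy)chroman-3-yl]-6-methoxy-4-(triisopropylsilyloxy)phenyl}lithium | COc1cc(O[Si](C(C)C)(C(C)C)C(C)C)cc([C@@H]2COc3cc(OCc4ccccc4)ccc3C2)c1[Li] | intermediate
18 | lithium 2-{(2R)-1-[3-(benzyloxy)phenoxy]-3-oxopropan-2-yl}-4,5-dimethoxyphenolate (ring-opened salt of 8) | [Li+].[O-]c1cc(OC)c(OC)cc1[C@@H](C=O)COc1cccc(OCc2ccccc2)c1 | intermediate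
19 | (2R)-3-[3-(benzyloxy)phenoxy]-1-{2-[(3R)-7-(benzyloxy)chroman-3-yl]-6-methoxy-4-(triisopropylsilyloxy)phenyl}-2-(2-hydroxy-4,5-dimethoxyphenyl)propan-1-ol (C1 epimers) | COc1cc(O[Si](C(C)C)(C(C)C)C(C)C)cc([C@@H]2COc3cc(OCc4ccccc4)ccc3C2)c1C(O)[C@@H](COc1cccc(OCc2ccccc2)c1)c1cc(OC)c(OC)cc1O | intermediate
20 | (2S,3R)-trans-3-{[3-(benzyloxy)phenoxy]methyl}-2-{2-[(3R)-7-(benzyloxy)chroman-3-yl]-6-methoxy-4-(triisopropylsilyloxy)phenyl}-5,6-dimethoxy-2,3-dihydro-1-benzofuran | COc1cc(O[Si](C(C)C)(C(C)C)C(C)C)cc([C@@H]2COc3cc(OCc4ccccc4)ccc3C2)c1[C@H]1Oc2cc(OC)c(OC)cc2[C@@H]1COc1cccc(OCc2ccccc2)c1 | intermediate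
21 | (3R,4S)-7-(benzyloxy)-4-{2-[(3R)-7-(benzyloxy)chroman-3-yl]-6-methoxy-4-(triisopropylsilyloxy)phenyl}-3-(2-hydroxy-4,5-dimethoxyphenyl)chroman | COc1cc(O)c(cc1OC)[C@@H]1COc2cc(OCc3ccccc3)ccc2[C@H]1c1c(OC)cc(O[Si](C(C)C)(C(C)C)C(C)C)cc1[C@@H]1COc2cc(OCc3ccccc3)ccc2C1 | intermediate
22 | (3R,4S)-3-(2-hydroxy-4,5-dimethoxyphenyl)-4-{4-hydroxy-2-[(3R)-7-hydroxychroman-3-yl]-6-methoxyphenyl}chroman-7-ol | COc1cc(O)c([C@@H]2COc3cc(O)ccc3[C@H]2c2c(OC)cc(O)cc2[C@@H]2COc3cc(O)ccc3C2)cc1OC | target

## Step count and risks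
Total steps: 11.

Longest linear sequence: 6. This is steps 5, 7, 8, 9, 10, 11, or equally steps 1, 2, 3, 4, 10, 11.

**Step 3.** The enamine of 4 can expel phenol 1 (retro-oxa-Michael), and attack on 5 could stray from C5.
- The fallback installs the aryl ether only after the C–C bond. It sets out from 5 and comes back to the route at 8.
- The same enamine arylation is run on commercial 3-[(tert-butyldimethylsilyl)oxy]propanal F1, whose silyloxy group is a far poorer leaving group. This gives (3R)-3-{[(tert-butyldimethylsilyl)oxy]methyl}-6-methoxy-2,3-dihydro-1-benzofuran-2,5-diol F2.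
- Me3SiCHN2 gives (3R)-3-{[(tert-butyldimethylsilyl)oxy]methyl}-5,6-dimethoxy-2,3-dihydro-1-benzofuran-2-ol F3.
- Camphorsulfonic acid in MeOH locks the lactol as its methyl acetal and removes the silyl group. This gives [(3R)-2,5,6-trimethoxy-2,3-dihydro-1-benzofuran-3-yl]methanol F4.
- Mitsunobu etherification (PPh3, DIAD) with 1 gives (3R)-3-{[3-(benzyloxy)phenoxy]methyl}-2,5,6-trimethoxy-2,3-dihydro-1-benzofuran F5, and dilute aqueous acid then gives 8.

**Step 8.** Bromine may enter the position para to OMe or ring A instead of C2'.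
- The fallback fixes the position by deprotonation and ipso substitution rather than by directing effects. It sets out from 10 and comes back at 14.
- LDA with Me3SiCl present (THF, −78 °C) removes the most acidic proton, the one between Br and OMe. This gives [2-bromo-6-methoxy-4-(triisopropylsilyloxy)phenyl]trimethylsilane F6.
- The α-arylation of step 7 with 12 gives rac-7-(benzyloxy)-3-[3-methoxy-2-(trimethylsilyl)-5-(triisopropylsilyloxy)phenyl]chroman-4-one F7.
- NBS in MeCN then replaces silicon by bromine at the same carbon to give 14.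

**Step 10.** The hindered aryllithium 17 may enolise 18, which would cause racemisation and loss of the aryloxide. The cation may also lose the C3 proton during the slow conversion of 20 into 21.
- The fallback reverses the order of the two C4–aryl bonds. It sets out from 8 and comes back at 21.
- Catalytic CF3CO2H in CH2Cl2 closes C4–C4a first through the lactol oxocarbenium ion. This gives (6aR,11aR)-3-(benzyloxy)-8,9-dimethoxy-6a,11a-dihydro-6H-[1]benzofuro[3,2-c]chromene F8, a cis-fused pterocarpan.
- F8 is activated with BF3·OEt2 at −78 °C in the presence of 17. The aryllithium attacks C11a anti to the aryl ring on C6a and releases the phenol, giving 21 directly.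
- In either version, residual minor enantiomers of the two halves end up as diastereomers of 21 and are removed by chromatography.

## Further compounds
F1 | step 3 | 3-[(tert-butyldimethylsilyl)oxy]propanal | CC(C)(C)[Si](C)(C)OCCC=O
F2 | step 3 | (3R)-3-{[(tert-butyldimethylsilyl)oxy]methyl}-6-methoxy-2,3-dihydro-1-benzofuran-2,5-diol | OC1Oc2cc(OC)c(O)cc2[C@@H]1CO[Si](C)(C)C(C)(C)C
F3 | step 3 | (3R)-3-{[(tert-butyldimethylsilyl)oxy]methyl}-5,6-dimethoxy-2,3-dihydro-1-benzofuran-2-ol | OC1Oc2cc(OC)c(OC)cc2[C@@H]1CO[Si](C)(C)C(C)(C)C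
F4 | step 3 | [(3R)-2,5,6-trimethoxy-2,3-dihydro-1-benzofuran-3-yl]methanol | COC1Oc2cc(OC)c(OC)cc2[C@@H]1CO
F5 | step 3 | (3R)-3-{[3-(benzyloxy)phenoxy]methyl}-2,5,6-trimethoxy-2,3-dihydro-1-benzofuran | COC1Oc2cc(OC)c(OC)cc2[C@@H]1COc1cccc(OCc2ccccc2)c1
F6 | step 8 | [2-bromo-6-methoxy-4-(triisopropylsilyloxy)phenyl]trimethylsilane | COc1cc(O[Si](C(C)C)(C(C)C)C(C)C)cc(Br)c1[Si](C)(C)C
F7 | step 8 | rac-7-(benzyloxy)-3-[3-methoxy-2-(trimethylsilyl)-5-(triisopropylsilyloxy)phenyl]chroman-4-one | O=C1C(COc2cc(OCc3ccccc3)ccc12)c1cc(O[Si](C(C)C)(C(C)C)C(C)C)cc(OC)c1[Si](C)(C)C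
F8 | step 10 | (6aR,11aR)-3-(benzyloxy)-8,9-dimethoxy-6a,11a-dihydro-6H-[1]benzofuro[3,2-c]chromene | COc1cc2O[C@H]3c4ccc(OCc5ccccc5)cc4OC[C@H]3c2cc1OC
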